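**Strategy.** The homoadamantane trione is cut back to one carbocycle: the cyclohexanone formed by the bridging C=O carbon, the geranyl bridgehead, the ring CH2, the cage CH, CMe2 and the benzoyl bridgehead. Its carbonyl is 1,4 to the cage CH and CMe2 is that CH's neighbour – the para pattern of a 2‑siloxydiene adding to 3‑methylbut‑2‑enal. One catalytic asymmetric Diels–Alder reaction of two purchased partners therefore closes this ring, makes the quaternary CMe2 carbon, sets the cage CH (R) and leaves an enol silane that marks the future geranyl carbon. The formyl group then grows into the malonate/cyclopentanone arm whose two carboxyl groups finally acylate both ring α‑carbons.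

Key step: step 1

Remarks on the chemistry (assumptions):
- The cycloadduct 3 has its enol double bond on the side away from CMe2, so its correct name is 6,6‑dimethyl‑4‑(trimethylsilyloxy)cyclohex‑3‑ene‑1‑carbaldehyde.
- 5 and 8 are carried as E/Z mixtures of the enol ether. 8–21 are carried as mixtures at the geranyl‑bearing carbon, and from 17 on as keto/enol tautomers of the 1,3‑diketone. These centres are planarised again before or in step 11 and are written without configuration.
- The sense of induction in step 1 is assigned from the accepted binding model of the catalyst; if the first run shows the opposite sense, the (R)‑catalyst is used and nothing else changes.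
- Every compound that brings carbon into a product is numbered and stands under Reactants; "Reagents that add atoms" names only un‑numbered reagents.

Step 1
Reactants: 1 2-(trimethylsilyloxy)buta-1,3-diene; 2 3-methylbut-2-enal
Product: 3 (1R)-6,6-dimethyl-4-(trimethylsilyloxy)cyclohex-3-ene-1-carbaldehyde
Conditions: (S)-B-(o-tolyl)-diphenylprolinol oxazaborolidine (20 mol %), Tf2NH (18 mol %), 1 (3 equiv), CH2Cl2, −40 → −20 °C; Et3N quench, filtration through basic alumina
Reagents that add atoms: none
Why: The protonated oxazaborolidine binds the formyl oxygen, lowers the LUMO of the s‑trans enal and lets the diene add in a concerted, asynchronous [4+2] cycloaddition, which is the mode by which the single new ring closes. The diene CH2 next to the C–OSi carbon (largest HOMO coefficient) bonds to the β‑carbon (CMe2) and the other terminus to the α‑carbon, giving the para adduct with the enol double bond remote from CMe2. The only new stereocentre, the α‑carbon, is set by the catalyst: the aryl group on the carbinol carbon covers one face of the bound enal, and by the usual formyl C–H···O binding model the (S)‑catalyst should expose the face that leads to the R aldehyde. The closest known reaction is the oxazaborolidinium‑catalysed Diels–Alder reaction of 2‑silyloxybutadienes with α‑substituted acroleins; a β,β‑dimethyl enal is less reactive, hence the high loading, excess diene and long reaction time. The step needs para regioselectivity, secured by the 2‑siloxy group, and face selectivity at the α‑carbon, secured by the catalyst; endo/exo selectivity is irrelevant because the adduct has one stereocentre.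

Step 2
Reactants: 3 (1R)-6,6-dimethyl-4-(trimethylsilyloxy)cyclohex-3-ene-1-carbaldehyde; 4 (methoxymethyl)triphenylphosphonium chloride
Product: 5 {[(4S)-4-(2-methoxyethenyl)-5,5-dimethylcyclohex-1-en-1-yl]oxy}trimethylsilane (E/Z mixture)
Conditions: 4, KHMDS, THF, 0 °C; then 3, −78 → 0 °C; non‑aqueous work‑up
Reagents that add atoms: none
Why: Wittig methoxymethylenation of the hindered aldehyde adds the second arm carbon as a base‑stable enol ether, and at −78 °C the ylide should neither epimerise the α‑stereocentre nor touch the enol silane.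

Step 3
Reactants: 5 {[(4S)-4-(2-methoxyethenyl)-5,5-dimethylcyclohex-1-en-1-yl]oxy}trimethylsilane; 6 geranyl bromide
Product: 8 (4S)-2-geranyl-4-(2-methoxyethenyl)-5,5-dimethylcyclohexan-1-one, via lithium enolate 7 (not isolated)
Conditions: MeLi (1.05 equiv), THF, 0 °C → rt; then 6, −78 → 0 °C
Reagents that add atoms: none
Why: Methyllithium cleaves the Si–O bond to the regiodefined lithium enolate, which is C‑alkylated by the allylic bromide before it can equilibrate (regiospecific enolate alkylation); the configuration at the new CH is irrelevant because this carbon is enolised again in step 11.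

Step 4
Reactants: 8 (4S)-2-geranyl-4-(2-methoxyethenyl)-5,5-dimethylcyclohexan-1-one
Product: 9 2-[(1S)-5-geranyl-2,2-dimethyl-4-oxocyclohexyl]acetaldehyde
Conditions: 1 M aq. HCl, THF, 0 °C → rt
Reagents that add atoms: water, O
Why: Acid‑catalysed enol ether hydrolysis (C‑protonation, hydration of the oxocarbenium ion, loss of methanol) unmasks the aldehyde; dilute acid at room temperature should spare the trisubstituted alkenes, and the ring stereocentre is now β to the carbonyl and cannot epimerise.

Step 5
Reactants: 9 2-[(1S)-5-geranyl-2,2-dimethyl-4-oxocyclohexyl]acetaldehyde; 10 diallyl malonate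
Product: 11 diallyl 2-[2-(5-geranyl-2,2-dimethyl-4-oxocyclohexyl)ethylidene]propanedioate
Conditions: piperidine (10 mol %), AcOH (10 mol %), 4 Å MS, CH2Cl2, rt
Reagents that add atoms: none
Why: Knoevenagel condensation – the unhindered aldehyde should condense with the malonate far faster than the α,α′‑substituted ring ketone, and removal of water drives it to the alkylidene malonate.

Step 6
Reactants: 11 diallyl 2-[2-(5-geranyl-2,2-dimethyl-4-oxocyclohexyl)ethylidene]propanedioate; 12 (1-methoxy-2-methylprop-1-enyloxy)trimethylsilane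
Product: 13 methyl 3-[bis(allyloxycarbonyl)methyl]-4-(5-geranyl-2,2-dimethyl-4-oxocyclohexyl)-2,2-dimethylbutanoate
Conditions: Cu(OTf)2 (10 mol %), (CF3)2CHOH (1.2 equiv), 12 (2 equiv, slow addition), CH2Cl2, −78 → −40 °C
Reagents that add atoms: none
Why: Lewis‑acid‑catalysed Mukaiyama–Michael addition – Cu(II) chelates only the 1,3‑diester, the ketene acetal adds to the β‑carbon and the fluorinated alcohol protonates the enolate and takes the silyl group; the new CH is set by substrate control, since the chain keeps its C–C bond anti to the ring CMe2 carbon, the chelated diester turns toward the ring C–H and not the ring CH2, and attack anti to the ring should give the configuration drawn (that of the target's cyclopentanone CH) with moderate selectivity, the minor epimer being removed by chromatography.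

Step 7
Reactants: 13 methyl 3-[bis(allyloxycarbonyl)methyl]-4-(5-geranyl-2,2-dimethyl-4-oxocyclohexyl)-2,2-dimethylbutanoate; 14 allyl bromoacetate
Product: 15 triallyl 3-[(5-geranyl-2,2-dimethyl-4-oxocyclohexyl)methyl]-4-methoxycarbonyl-4-methylpentane-1,2,2-tricarboxylate
Conditions: NaH (1.05 equiv), DMF, 0 °C; then 14, 0 °C → rt
Reagents that add atoms: none
Why: Malonate alkylation (SN2) – one equivalent of NaH removes only the malonate proton, and the anion displaces bromide from the α‑bromo ester, which makes the malonate carbon quaternary and brings in the future cyclopentanone CH2.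

Step 8
Reactants: 15 triallyl 3-[(5-geranyl-2,2-dimethyl-4-oxocyclohexyl)methyl]-4-methoxycarbonyl-4-methylpentane-1,2,2-tricarboxylate; 16 benzoyl chloride
Product: 17 triallyl 3-[(3-benzoyl-5-geranyl-2,2-dimethyl-4-oxocyclohexyl)methyl]-4-methoxycarbonyl-4-methylpentane-1,2,2-tricarboxylate
Conditions: MgBr2·OEt2 (2.5 equiv), i-Pr2NEt (3 equiv), 16 (1.1 equiv), CH2Cl2, rt
Reagents that add atoms: none
Why: Soft‑enolisation C‑acylation – Mg(II)/amine enolises only the ketone (the esters are untouched), and acylation should occur at the CH2 between C=O and CMe2 because only this site gives the chelated magnesium 1,3‑diketonate, the geranyl‑bearing carbon being tertiary and hindered; placing this step before the cyclopentanone exists avoids a second enolisable ketone.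

Step 9
Reactants: 17 triallyl 3-[(3-benzoyl-5-geranyl-2,2-dimethyl-4-oxocyclohexyl)methyl]-4-methoxycarbonyl-4-methylpentane-1,2,2-tricarboxylate
Product: 18 triallyl 5-[(3-benzoyl-5-geranyl-2,2-dimethyl-4-oxocyclohexyl)methyl]-4,4-dimethyl-3-oxocyclopentane-1,1,2-tricarboxylate
Conditions: KHMDS (2.2 equiv), THF, −78 → 0 °C; 1 M HCl
Reagents that add atoms: none
Why: Dieckmann condensation – the first equivalent of base parks the 1,3‑diketone as its enolate, the second deprotonates the only remaining acidic CH2 (α to the allyl acetate ester), which attacks the neopentyl methyl ester in a 5‑exo‑trig closure, and deprotonation of the resulting β‑keto ester drives the reaction.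

Step 10
Reactants: 18 triallyl 5-[(3-benzoyl-5-geranyl-2,2-dimethyl-4-oxocyclohexyl)methyl]-4,4-dimethyl-3-oxocyclopentane-1,1,2-tricarboxylate
Product: 20 2-[(3-benzoyl-5-geranyl-2,2-dimethyl-4-oxocyclohexyl)methyl]-3,3-dimethyl-4-oxocyclopentane-1,1-dicarboxylic acid, via triacid 19 (not isolated)
Conditions: Pd(PPh3)4 (5 mol %), HCO2H (5 equiv), Et3N (6 equiv), THF, rt → 40 °C
Reagents that add atoms: none
Why: Pd(0)‑catalysed allyl transfer to formate (π‑allyl hydrogenolysis) cleaves all three allyl esters under near‑neutral conditions; the β‑keto acid loses CO2 to give the cyclopentanone, while the disubstituted malonic acid is stable at this temperature and the geranyl alkenes are not touched.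

Step 11
Reactants: 20 2-[(3-benzoyl-5-geranyl-2,2-dimethyl-4-oxocyclohexyl)methyl]-3,3-dimethyl-4-oxocyclopentane-1,1-dicarboxylic acid
Product: 22 CNP0110281.1 (target), via bis(acid chloride) 21 (not isolated)
Conditions: 1-chloro-N,N,2-trimethylprop-1-en-1-amine (2.1 equiv), CH2Cl2, 0 °C; then MgBr2·OEt2 (3 equiv), i-Pr2NEt (4 equiv), CH2Cl2 (0.002 M), 0 °C → rt
Reagents that add atoms: none
Why: Proposed new method: the α‑chloroenamine turns both carboxyl groups into acid chlorides without releasing HCl, Mg(II)/amine then forms the chelated 1,3‑diketonate, which is acylated at carbon by the acid chloride held axially above it (O‑acylation would need a bridgehead enol ester), and soft enolisation of the remaining α‑C–H toward the geranyl carbon lets the second acid chloride close the six‑membered trione ring, the tether forcing both new bonds onto the face of the arm so that the two bridgeheads and the carbon between the new ketones are set automatically; the closest known reactions are the Mg‑mediated soft‑enolisation acylation of ketones with acid chlorides and the α,α′‑annulation of cyclohexanone enol derivatives with malonyl dichloride, neither shown for a tethered disubstituted malonyl unit or for a triacylmethane carbon.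

**Compound list**

1 | 2-(trimethylsilyloxy)buta-1,3-diene | C=CC(=C)O[Si](C)(C)C | starting material
2 | 3-methylbut-2-enal | CC(C)=CC=O | starting material
3 | (1R)-6,6-dimethyl-4-(trimethylsilyloxy)cyclohex-3-ene-1-carbaldehyde | O=C[C@@H]1CC=C(O[Si](C)(C)C)CC1(C)C | intermediate
4 | (methoxymethyl)triphenylphosphonium chloride | COC[P+](c1ccccc1)(c1ccccc1)c1ccccc1.[Cl-] | starting material
5 | {[(4S)-4-(2-methoxyethenyl)-5,5-dimethylcyclohex-1-en-1-yl]oxy}trimethylsilane (E/Z mixture) | COC=C[C@@H]1CC=C(O[Si](C)(C)C)CC1(C)C | intermediate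
6 | geranyl bromide, (2E)-1-bromo-3,7-dimethylocta-2,6-diene | CC(C)=CCC/C(C)=C/CBr | starting material
7 | lithium (4S)-4-(2-methoxyethenyl)-5,5-dimethylcyclohex-1-en-1-olate | COC=C[C@@H]1CC=C(O[Li])CC1(C)C | intermediate
8 | (4S)-2-[(2E)-3,7-dimethylocta-2,6-dien-1-yl]-4-(2-methoxyethenyl)-5,5-dimethylcyclohexan-1-one (C-2 epimers, E/Z enol ether) | CC(C)=CCC/C(C)=C/CC1C[C@@H](C=COC)C(C)(C)CC1=O | intermediate
9 | 2-[(1S)-5-geranyl-2,2-dimethyl-4-oxocyclohexyl]acetaldehyde | CC(C)=CCC/C(C)=C/CC1C[C@@H](CC=O)C(C)(C)CC1=O | intermediate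
10 | diallyl malonate (diprop-2-enyl propanedioate) | C=CCOC(=O)CC(=O)OCC=C | starting material
11 | diallyl 2-[2-(5-geranyl-2,2-dimethyl-4-oxocyclohexyl)ethylidene]propanedioate (ring CH as in 9) | CC(C)=CCC/C(C)=C/CC1C[C@@H](CC=C(C(=O)OCC=C)C(=O)OCC=C)C(C)(C)CC1=O | intermediate
12 | (1-methoxy-2-methylprop-1-enyloxy)trimethylsilane | COC(O[Si](C)(C)C)=C(C)C | starting material
13 | methyl 3-[bis(allyloxycarbonyl)methyl]-4-(5-geranyl-2,2-dimethyl-4-oxocyclohexyl)-2,2-dimethylbutanoate (ring CH as in 9; butanoate C-3 as the target's cyclopentanone CH) | CC(C)=CCC/C(C)=C/CC1C[C@@H](C[C@H](C(C(=O)OCC=C)C(=O)OCC=C)C(C)(C)C(=O)OC)C(C)(C)CC1=O | intermediate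
14 | allyl bromoacetate | C=CCOC(=O)CBr | starting material
15 | triallyl 3-[(5-geranyl-2,2-dimethyl-4-oxocyclohexyl)methyl]-4-methoxycarbonyl-4-methylpentane-1,2,2-tricarboxylate (stereocentres as in 13) | CC(C)=CCC/C(C)=C/CC1C[C@@H](C[C@H](C(CC(=O)OCC=C)(C(=O)OCC=C)C(=O)OCC=C)C(C)(C)C(=O)OC)C(C)(C)CC1=O | intermediate
16 | benzoyl chloride | O=C(Cl)c1ccccc1 | starting material
17 | triallyl 3-[(3-benzoyl-5-geranyl-2,2-dimethyl-4-oxocyclohexyl)methyl]-4-methoxycarbonyl-4-methylpentane-1,2,2-tricarboxylate (1,3-diketone, keto/enol) | CC(C)=CCC/C(C)=C/CC1C[C@@H](C[C@H](C(CC(=O)OCC=C)(C(=O)OCC=C)C(=O)OCC=C)C(C)(C)C(=O)OC)C(C)(C)C(C(=O)c2ccccc2)C1=O | intermediate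
18 | triallyl 5-[(3-benzoyl-5-geranyl-2,2-dimethyl-4-oxocyclohexyl)methyl]-4,4-dimethyl-3-oxocyclopentane-1,1,2-tricarboxylate | CC(C)=CCC/C(C)=C/CC1C[C@@H](C[C@H]2C(C)(C)C(=O)C(C(=O)OCC=C)C2(C(=O)OCC=C)C(=O)OCC=C)C(C)(C)C(C(=O)c2ccccc2)C1=O | intermediate
19 | 5-[(3-benzoyl-5-geranyl-2,2-dimethyl-4-oxocyclohexyl)methyl]-4,4-dimethyl-3-oxocyclopentane-1,1,2-tricarboxylic acid | CC(C)=CCC/C(C)=C/CC1C[C@@H](C[C@H]2C(C)(C)C(=O)C(C(=O)O)C2(C(=O)O)C(=O)O)C(C)(C)C(C(=O)c2ccccc2)C1=O | intermediate
20 | 2-[(3-benzoyl-5-geranyl-2,2-dimethyl-4-oxocyclohexyl)methyl]-3,3-dimethyl-4-oxocyclopentane-1,1-dicarboxylic acid | CC(C)=CCC/C(C)=C/CC1C[C@@H](C[C@H]2C(C)(C)C(=O)CC2(C(=O)O)C(=O)O)C(C)(C)C(C(=O)c2ccccc2)C1=O | intermediate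
21 | 2-[(3-benzoyl-5-geranyl-2,2-dimethyl-4-oxocyclohexyl)methyl]-3,3-dimethyl-4-oxocyclopentane-1,1-dicarbonyl dichloride | CC(C)=CCC/C(C)=C/CC1C[C@@H](C[C@H]2C(C)(C)C(=O)CC2(C(=O)Cl)C(=O)Cl)C(C)(C)C(C(=O)c2ccccc2)C1=O | intermediate
22 | CNP0110281.1: homoadamantane trione with fused 2,2-dimethylcyclopentanone, geranyl and benzoyl bridgeheads | CC(C)=CCC/C(C)=C/C[C@@]12C[C@H]3C[C@H]4C(C)(C)C(=O)C[C@]4(C1=O)C(=O)[C@@](C(=O)c1ccccc1)(C2=O)C3(C)C | target

**Totals.** 11 steps; longest linear sequence 11 steps (1 + 2 → 22).

**Steps most likely to fail**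

1. Step 11 (the step carrying the label). The chloroenamine may chlorinate the enolised 1,3‑diketone, or the sequence may stall after the first ring closure because the remaining simple ketone enolises too slowly, leaving an acid chloride that hydrolyses and decarboxylates on work‑up. Fallback (known chemistry), from 20 back to 22: carbodiimide esterification (DCC, C6F5OH, EtOAc, 0 °C) gives the isolable bis(pentafluorophenyl) ester F1 without any chlorinating agent. F1 is then closed twice by the established soft‑enolisation acylation of ketones with pentafluorophenyl esters (MgBr2·OEt2, i‑Pr2NEt, CH2Cl2, high dilution, rt → 40 °C).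

2. Step 1. The β,β‑disubstituted enal may react too slowly, so that protodesilylation or oligomerisation of the diene takes over, or the face selectivity may be insufficient. Fallback without a cycloaddition; no numbered compound precedes step 1, so it bypasses 1–5 and 7–8, still uses 6, and rejoins the route at 9.
   - Purchased 4,4‑dimethylcyclohex‑2‑en‑1‑one F2 is reduced (BH3·SMe2, (S)‑Me‑CBS catalyst) to (R)‑4,4‑dimethylcyclohex‑2‑en‑1‑ol F3.
   - Johnson–Claisen rearrangement (MeC(OEt)3, cat. EtCO2H, 140 °C) transfers the carbinol configuration suprafacially to the carbon next to CMe2 and gives ethyl 2‑[(1R)‑6,6‑dimethylcyclohex‑2‑en‑1‑yl]acetate F4.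
   - Allylic oxidation of the ring CH2 (CrO3·3,5‑dimethylpyrazole) gives ethyl 2‑[(1R)‑6,6‑dimethyl‑4‑oxocyclohex‑2‑en‑1‑yl]acetate F5.
   - Conjugate reduction with L‑Selectride and trapping of the regiodefined enolate with 6 gives ethyl 2‑(5‑geranyl‑2,2‑dimethyl‑4‑oxocyclohexyl)acetate F6.
   - LiAlH4 gives 4‑(2‑hydroxyethyl)‑2‑geranyl‑5,5‑dimethylcyclohexan‑1‑ol F7, and Swern oxidation of both alcohols returns to 9.

3. Step 6. Facial selectivity at the new CH rests on 1,3‑induction through a CH2 group and may be poor; aldol‑type attack on the ring ketone is a lesser risk. Fallback with reagent control, from 11 back to 18: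
   - A Cu(II)–tert‑butyl‑bis(oxazoline) hexafluoroantimonate catalyst (the antipode matched to the substrate bias) with the trimethylsilyl ketene acetal of S‑tert‑butyl 2‑methylpropanethioate and (CF3)2CHOH gives the thioester adduct S‑tert‑butyl 3‑[bis(allyloxycarbonyl)methyl]‑4‑(5‑geranyl‑2,2‑dimethyl‑4‑oxocyclohexyl)‑2,2‑dimethylbutanethioate F8.
   - Alkylation as in step 7 gives the thioester analogue of 15 F9, and benzoylation as in step 8 gives the thioester analogue of 17 F10.
   - The Dieckmann condensation of step 9, now onto the more electrophilic thioester, returns to 18.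

Further compounds
F1 | step 11 | bis(pentafluorophenyl) 2-[(3-benzoyl-5-geranyl-2,2-dimethyl-4-oxocyclohexyl)methyl]-3,3-dimethyl-4-oxocyclopentane-1,1-dicarboxylate | CC(C)=CCC/C(C)=C/CC1C[C@@H](C[C@H]2C(C)(C)C(=O)CC2(C(=O)Oc2c(F)c(F)c(F)c(F)c2F)C(=O)Oc2c(F)c(F)c(F)c(F)c2F)C(C)(C)C(C(=O)c2ccccc2)C1=O
F2 | step 1 | 4,4-dimethylcyclohex-2-en-1-one | CC1(C)CCC(=O)C=C1
F3 | step 1 | (R)-4,4-dimethylcyclohex-2-en-1-ol | O[C@H]1C=CC(C)(C)CC1
F4 | step 1 | ethyl 2-[(1R)-6,6-dimethylcyclohex-2-en-1-yl]acetate | CCOC(=O)C[C@@H]1C=CCCC1(C)C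
F5 | step 1 | ethyl 2-[(1R)-6,6-dimethyl-4-oxocyclohex-2-en-1-yl]acetate | CCOC(=O)C[C@@H]1C=CC(=O)CC1(C)C
F6 | step 1 | ethyl 2-(5-geranyl-2,2-dimethyl-4-oxocyclohexyl)acetate (ring CH as in 9) | CC(C)=CCC/C(C)=C/CC1C[C@@H](CC(=O)OCC)C(C)(C)CC1=O
F7 | step 1 | 4-(2-hydroxyethyl)-2-geranyl-5,5-dimethylcyclohexan-1-ol (ring CH as in 9) | CC(C)=CCC/C(C)=C/CC1C[C@@H](CCO)C(C)(C)CC1O
F8 | step 6 | S-tert-butyl 3-[bis(allyloxycarbonyl)methyl]-4-(5-geranyl-2,2-dimethyl-4-oxocyclohexyl)-2,2-dimethylbutanethioate | CC(C)=CCC/C(C)=C/CC1C[C@@H](C[C@H](C(C(=O)OCC=C)C(=O)OCC=C)C(C)(C)C(=O)SC(C)(C)C)C(C)(C)CC1=O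
F9 | step 6 | thioester analogue of 15 (COS-t-Bu in place of CO2Me) | CC(C)=CCC/C(C)=C/CC1C[C@@H](C[C@H](C(CC(=O)OCC=C)(C(=O)OCC=C)C(=O)OCC=C)C(C)(C)C(=O)SC(C)(C)C)C(C)(C)CC1=O
F10 | step 6 | thioester analogue of 17 (COS-t-Bu in place of CO2Me) | CC(C)=CCC/C(C)=C/CC1C[C@@H](C[C@H](C(CC(=O)OCC=C)(C(=O)OCC=C)C(=O)OCC=C)C(C)(C)C(=O)SC(C)(C)C)C(C)(C)C(C(=O)c2ccccc2)C1=O
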